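The seven-membered ring is read as a latent cyclohepta-1,4-diene (guaiane numbering): its lone methylene C9 lies between the tetrasubstituted C1=C10 alkene and C8, whose hydroxyl trans to the C7 side chain is the signature of hydroborating a C7=C8 alkene. Both ring alkenes are therefore made in one ruthenium-catalysed operation from cyclopentane 11, which carries a C1 methylidene and a C7 acrylate, and 2-methylpenta-1,4-diene, which supplies C8, C9, C10 and the C10 methyl: cross-metathesis joins C7 to C8, ring-closing metathesis joins C1 to C10 and closes the ring. Methyl addition, hydroboration and acylation finish the synthesis.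

Key step: step 8

Remark: atom labels follow guaiane numbering of the target (C1 and C5 ring-fusion carbons, C4 the methyl-bearing carbon of the five-membered ring, C7 the carbon carrying the 2-hydroxypropan-2-yl group C11, C8 the acyloxy carbon, C9 the ring methylene, C10 the vinylic carbon carrying methyl C14).

Step 1
Reactants: 1 3-methylcyclopent-2-en-1-one
Product: 2 2-iodo-3-methylcyclopent-2-en-1-one
Conditions: I2, pyridine, CH2Cl2, 0 °C to rt
Reagents that add atoms: iodine, II
Why: α-Iodination of the enone by the pyridine-promoted addition–iodination–elimination pathway should give the 2-iodoenone; no stereocentre is formed.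

Step 2
Reactants: 2 2-iodo-3-methylcyclopent-2-en-1-one; 3 (3-ethoxy-3-oxopropyl)zinc bromide
Product: 4 ethyl 3-(2-methyl-5-oxocyclopent-1-en-1-yl)propanoate
Conditions: Pd(PPh3)4 (cat.), THF, 50 °C
Reagents that add atoms: none
Why: Negishi cross-coupling of the alkenyl iodide with the ester-bearing alkylzinc reagent should install the C6–C7–C11 chain at the enone α-carbon without touching ketone or ester.

Step 3
Reactants: 4 ethyl 3-(2-methyl-5-oxocyclopent-1-en-1-yl)propanoate
Product: 5 ethyl 3-[(5S)-5-hydroxy-2-methylcyclopent-1-en-1-yl]propanoate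
Conditions: (R)-2-methyl-CBS-oxazaborolidine (0.2 equiv), catecholborane, toluene, −78 °C
Reagents that add atoms: none
Why: Corey–Bakshi–Shibata reduction, in which the substituted alkene carbon acts as the large ketone substituent, should give the 5S allylic alcohol whose hydroxyl later directs both ring hydrogens.

Step 4
Reactants: 5 ethyl 3-[(5S)-5-hydroxy-2-methylcyclopent-1-en-1-yl]propanoate
Product: 6 ethyl 3-[(1S,2S,5S)-2-hydroxy-5-methylcyclopentyl]propanoate
Conditions: [Ir(cod)(PCy3)(py)]PF6 (10 mol%), H2 (1 atm), CH2Cl2, 0 °C to rt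
Reagents that add atoms: none
Why: Hydroxyl-directed hydrogenation with the cationic iridium catalyst should deliver both hydrogens to the tetrasubstituted alkene from the face of the bound hydroxyl, setting C4 and C5 with the methyl group and the side chain cis to each other.

Step 5
Reactants: 6 ethyl 3-[(1S,2S,5S)-2-hydroxy-5-methylcyclopentyl]propanoate
Product: 7 ethyl 3-[(1S,2S)-2-methyl-5-oxocyclopentyl]propanoate
Conditions: Dess–Martin periodinane, NaHCO3, CH2Cl2, 0 °C to rt
Reagents that add atoms: none
Why: Dess–Martin oxidation under buffered neutral conditions should give the cis-2,3-disubstituted cyclopentanone without epimerising the C5 centre next to the new ketone.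

Step 6
Reactants: 7 ethyl 3-[(1S,2S)-2-methyl-5-oxocyclopentyl]propanoate
Product: 8 ethyl 3-[(1S,2S)-2-methyl-5-methylidenecyclopentyl]propanoate
Conditions: Zn, CH2Br2, TiCl4, THF/CH2Cl2, 0 °C to rt
Reagents that add atoms: dibromomethane, BrCBr
Why: Takai–Lombardo methylenation with the non-basic zinc/titanium reagent should convert the ketone into the C1 methylidene chemoselectively (ester untouched) and without epimerising C5, which is no longer enolisable afterwards.

Step 7
Reactants: 8 ethyl 3-[(1S,2S)-2-methyl-5-methylidenecyclopentyl]propanoate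
Product: 11 ethyl 2-{[(1S,2S)-2-methyl-5-methylidenecyclopentyl]methyl}prop-2-enoate, via Mannich base 9 (not isolated), via trimethylammonium iodide 10 (not isolated)
Conditions: LiN(iPr)2, THF, −78 °C; CH2=NMe2+ I−, −78 °C to rt; MeI, rt; DBU, rt
Reagents that add atoms: N,N-dimethylmethyleneiminium iodide (Eschenmoser's salt), C=[N+](C)C.[I-]; iodomethane, CI (its methyl group is carried by 10 and leaves as trimethylamine)
Why: Aminomethylation of the ester enolate (the only acidic C–H is α to the ester), quaternisation and base-induced elimination of trimethylamine (Eschenmoser methylenation) should give the 2-substituted acrylate at C7.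

Step 8
Reactants: 11 ethyl 2-{[(1S,2S)-2-methyl-5-methylidenecyclopentyl]methyl}prop-2-enoate; 12 2-methylpenta-1,4-diene
Product: 14 ethyl (3S,3aS)-3,8-dimethyl-1,2,3,3a,4,7-hexahydroazulene-5-carboxylate, via cross-metathesis triene 13 (not isolated)
Conditions: 12 (5 equiv), RuCl2(=CH-C6H4-2-OiPr)(H2ITol) [H2ITol = 1,3-bis(2-methylphenyl)imidazolidin-2-ylidene] (10 mol%), 1,4-benzoquinone (20 mol%), toluene, 45 °C then 90 °C, argon purge
Reagents that add atoms: none
Why: Proposed new method: the ruthenium alkylidene loads onto the monosubstituted terminus of 12, the resulting alkylidene cross-metathesises with the electron-poor 1,1-disubstituted acrylate of 11 to give the (E)-enoate 13 (C7=C8), and a second cycle on the two remaining 1,1-disubstituted alkenes closes C1=C10 with loss of ethene. The closest known reaction types are cross-metathesis of 2-substituted acrylates with terminal alkenes to trisubstituted enoates and ring-closing metathesis to tetrasubstituted cycloalkenes with N-o-tolyl carbene ruthenium catalysts; their two-component union into a (4+3) annulation is the untested part. The seven-membered carbocycle is closed by ring-closing metathesis between the C1 methylidene and the 2-propenyl terminus at C10. No stereocentre is created and C4 and C5 are untouched; the thermodynamically favoured E geometry of C7=C8 places C9 cis to C6, as the ring requires. The step needs the monosubstituted end of 12 to pair with C7 and not with the C1 methylidene: the acrylate is the matched, non-homodimerising partner, and a mis-paired triene could ring-close only to an ester-bearing tetrasubstituted alkene, so it should return to the pool by ethenolysis while the productive path is drained by ring closure and loss of ethene. Benzoquinone should suppress ruthenium hydride migration of the skipped diene.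

Step 9
Reactants: 14 ethyl (3S,3aS)-3,8-dimethyl-1,2,3,3a,4,7-hexahydroazulene-5-carboxylate
Product: 15 2-[(3S,3aS)-3,8-dimethyl-1,2,3,3a,4,7-hexahydroazulen-5-yl]propan-2-ol
Conditions: MeLi (3 equiv), CeCl3, THF, −78 to 0 °C
Reagents that add atoms: methyllithium, [Li]C
Why: Double 1,2-addition of the weakly basic organocerium reagent to the conjugated ester should give the tertiary allylic alcohol at C11 while avoiding γ-deprotonation at the doubly allylic C9.

Step 10
Reactants: 15 2-[(3S,3aS)-3,8-dimethyl-1,2,3,3a,4,7-hexahydroazulen-5-yl]propan-2-ol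
Product: 16 (3S,3aS,5S,6S)-5-(2-hydroxypropan-2-yl)-3,8-dimethyl-1,2,3,3a,4,5,6,7-octahydroazulen-6-ol
Conditions: BH3·THF (2.2 equiv), THF, 0 °C; then NaOH, H2O2, 0 °C to rt
Reagents that add atoms: hydrogen peroxide, OO
Why: Hydroboration–oxidation should place boron at the less substituted C8 of the trisubstituted C7=C8 alkene by syn addition (so the C7 side chain and the C8 hydroxyl end up trans) from the face anti to the C4 methyl and syn to H-5, setting 7S and 8S, while the tetrasubstituted C1=C10 alkene is too hindered to react.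

Step 11
Reactants: 16 (3S,3aS,5S,6S)-5-(2-hydroxypropan-2-yl)-3,8-dimethyl-1,2,3,3a,4,5,6,7-octahydroazulen-6-ol; 17 (2E)-3-[4-(acetyloxy)phenyl]prop-2-enoic acid
Product: 18 (3S,3aS,5S,6S)-5-(2-hydroxypropan-2-yl)-3,8-dimethyl-1,2,3,3a,4,5,6,7-octahydroazulen-6-yl (2E)-3-[4-(acetyloxy)phenyl]prop-2-enoate
Conditions: DCC, DMAP (cat.), CH2Cl2, 0 °C to rt
Reagents that add atoms: none
Why: Steglich esterification should acylate only the secondary C8 hydroxyl, the tertiary C11 hydroxyl being inert under carbodiimide/DMAP conditions, with the E cinnamate geometry retained.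

Step 12
Reactants: 18 (3S,3aS,5S,6S)-5-(2-hydroxypropan-2-yl)-3,8-dimethyl-1,2,3,3a,4,5,6,7-octahydroazulen-6-yl (2E)-3-[4-(acetyloxy)phenyl]prop-2-enoate
Product: 19 (3S,3aS,5S,6S)-5-(2-hydroxypropan-2-yl)-3,8-dimethyl-1,2,3,3a,4,5,6,7-octahydroazulen-6-yl (2E)-3-(4-hydroxyphenyl)prop-2-enoate
Conditions: K2CO3 (cat.), MeOH, 0 °C
Reagents that add atoms: none
Why: Base-catalysed methanolysis should remove the phenolic acetate, which is far more electrophilic than the hindered secondary cinnamate ester, to give the target.

Compound list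
1 | 3-methylcyclopent-2-en-1-one | O=C1CCC(C)=C1 | starting material
2 | 2-iodo-3-methylcyclopent-2-en-1-one | O=C1CCC(C)=C1I | intermediate
3 | (3-ethoxy-3-oxopropyl)zinc bromide | CCOC(=O)CC[Zn]Br | starting material
4 | ethyl 3-(2-methyl-5-oxocyclopent-1-en-1-yl)propanoate | O=C1CCC(C)=C1CCC(=O)OCC | intermediate
5 | ethyl 3-[(5S)-5-hydroxy-2-methylcyclopent-1-en-1-yl]propanoate | O[C@H]1CCC(C)=C1CCC(=O)OCC | intermediate
6 | ethyl 3-[(1S,2S,5S)-2-hydroxy-5-methylcyclopentyl]propanoate | O[C@H]1CC[C@H](C)[C@@H]1CCC(=O)OCC | intermediate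
7 | ethyl 3-[(1S,2S)-2-methyl-5-oxocyclopentyl]propanoate | O=C1CC[C@H](C)[C@@H]1CCC(=O)OCC | intermediate
8 | ethyl 3-[(1S,2S)-2-methyl-5-methylidenecyclopentyl]propanoate | C=C1CC[C@H](C)[C@@H]1CCC(=O)OCC | intermediate
9 | ethyl 2-[(dimethylamino)methyl]-3-[(1S,2S)-2-methyl-5-methylidenecyclopentyl]propanoate (both C-2 epimers) | C=C1CC[C@H](C)[C@@H]1CC(CN(C)C)C(=O)OCC | intermediate (not isolated)
10 | {2-(ethoxycarbonyl)-3-[(1S,2S)-2-methyl-5-methylidenecyclopentyl]propyl}trimethylammonium iodide | C=C1CC[C@H](C)[C@@H]1CC(C[N+](C)(C)C)C(=O)OCC.[I-] | intermediate (not isolated)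
11 | ethyl 2-{[(1S,2S)-2-methyl-5-methylidenecyclopentyl]methyl}prop-2-enoate | C=C1CC[C@H](C)[C@@H]1CC(=C)C(=O)OCC | intermediate
12 | 2-methylpenta-1,4-diene | C=C(C)CC=C | starting material
13 | ethyl (2E)-5-methyl-2-{[(1S,2S)-2-methyl-5-methylidenecyclopentyl]methyl}hexa-2,5-dienoate | C=C1CC[C@H](C)[C@@H]1C/C(C(=O)OCC)=C\CC(C)=C | intermediate (not isolated)
14 | ethyl (3S,3aS)-3,8-dimethyl-1,2,3,3a,4,7-hexahydroazulene-5-carboxylate | CC1=C2CC[C@H](C)[C@@H]2CC(C(=O)OCC)=CC1 | intermediate
15 | 2-[(3S,3aS)-3,8-dimethyl-1,2,3,3a,4,7-hexahydroazulen-5-yl]propan-2-ol | CC1=C2CC[C@H](C)[C@@H]2CC(C(C)(C)O)=CC1 | intermediate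
16 | (3S,3aS,5S,6S)-5-(2-hydroxypropan-2-yl)-3,8-dimethyl-1,2,3,3a,4,5,6,7-octahydroazulen-6-ol | CC1=C2CC[C@H](C)[C@@H]2C[C@H](C(C)(C)O)[C@@H](O)C1 | intermediate
17 | (2E)-3-[4-(acetyloxy)phenyl]prop-2-enoic acid | CC(=O)Oc1ccc(/C=C/C(=O)O)cc1 | starting material
18 | (3S,3aS,5S,6S)-5-(2-hydroxypropan-2-yl)-3,8-dimethyl-1,2,3,3a,4,5,6,7-octahydroazulen-6-yl (2E)-3-[4-(acetyloxy)phenyl]prop-2-enoate | CC1=C2CC[C@H](C)[C@@H]2C[C@H](C(C)(C)O)[C@@H](OC(=O)/C=C/c2ccc(OC(C)=O)cc2)C1 | intermediate
19 | (3S,3aS,5S,6S)-5-(2-hydroxypropan-2-yl)-3,8-dimethyl-1,2,3,3a,4,5,6,7-octahydroazulen-6-yl (2E)-3-(4-hydroxyphenyl)prop-2-enoate | CC1=C2CC[C@H](C)[C@@H]2C[C@H](C(C)(C)O)[C@@H](OC(=O)/C=C/c2ccc(O)cc2)C1 | target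

Total step count: 12
Longest linear sequence: 12 steps (1 to 19)

Steps most likely to fail

Step 8 (proposed new method). The cross-metathesis may pair the diene with the C1 methylidene instead of the acrylate, or the catalyst may decompose before the tetrasubstituted ring closure is complete. The fallback uses known reactions only, sets out from 11 and comes back at 14. The electron-rich exocyclic methylidene of 11 is cleaved selectively by ozonolysis (O3, pyridine, CH2Cl2, −78 °C; then Me2S), leaving the electron-poor acrylate, to give ethyl 2-{[(1S,2S)-2-methyl-5-oxocyclopentyl]methyl}prop-2-enoate F1. Cross-metathesis of its only alkene with commercial pent-4-en-2-one (second-generation Hoveyda–Grubbs catalyst, RuCl2(H2IMes)(=CH-C6H4-2-OiPr), CH2Cl2, 40 °C) should give ethyl (2E)-2-{[(1S,2S)-2-methyl-5-oxocyclopentyl]methyl}-5-oxohex-2-enoate F2. Intramolecular McMurry coupling of the two ketones (TiCl3(DME)1.5, Zn–Cu couple, DME, reflux, high dilution) then closes C1=C10 and gives 14.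

Step 10. Borane may add with poor facial selectivity at C7=C8, or attack the C1=C10 alkene as well. The fallback sets out from 14 and comes back at 16, with C8 set by a catalyst instead of by the substrate. Copper-catalysed conjugate borylation of the enoate (CuCl, NaOtBu, a chiral Josiphos-type bisphosphine, B2pin2, MeOH, THF) should give ethyl (3S,3aS,5S,6S)-3,8-dimethyl-6-(4,4,5,5-tetramethyl-1,3,2-dioxaborolan-2-yl)-1,2,3,3a,4,5,6,7-octahydroazulene-5-carboxylate F3; if protonation gives the cis ester, C7 is equilibrated to the trans arrangement with NaOEt in EtOH. Oxidation (NaBO3, THF/H2O) gives ethyl (3S,3aS,5S,6S)-6-hydroxy-3,8-dimethyl-1,2,3,3a,4,5,6,7-octahydroazulene-5-carboxylate F4, and MeLi/CeCl3 (THF, −78 °C) converts the ester into the tertiary alcohol 16.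

Step 4. The iridium catalyst may be deactivated on the tetrasubstituted alkene, or direction by the hydroxyl may be incomplete and give the all-cis isomer. The fallback sets out from enone 4 and comes back at ketone 7, replacing steps 3 to 5. Both hydrogens are delivered to the enone C=C by cis-selective asymmetric hydrogenation with a cationic ruthenium hydride diphosphine catalyst, [RuH(Me-DuPhos)(cyclooctatriene)]BF4 (ligand antipode chosen for the 1S,2S product), H2 (90 bar), CH2Cl2. This is the reaction type used for cis-2,3-dialkylcyclopentanones, and it makes no new compound.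

Further compounds
F1 | step 8 | ethyl 2-{[(1S,2S)-2-methyl-5-oxocyclopentyl]methyl}prop-2-enoate | O=C1CC[C@H](C)[C@@H]1CC(=C)C(=O)OCC
F2 | step 8 | ethyl (2E)-2-{[(1S,2S)-2-methyl-5-oxocyclopentyl]methyl}-5-oxohex-2-enoate | O=C1CC[C@H](C)[C@@H]1C/C(C(=O)OCC)=C\CC(C)=O
F3 | step 10 | ethyl (3S,3aS,5S,6S)-3,8-dimethyl-6-(4,4,5,5-tetramethyl-1,3,2-dioxaborolan-2-yl)-1,2,3,3a,4,5,6,7-octahydroazulene-5-carboxylate | CC1=C2CC[C@H](C)[C@@H]2C[C@H](C(=O)OCC)[C@@H](B3OC(C)(C)C(C)(C)O3)C1
F4 | step 10 | ethyl (3S,3aS,5S,6S)-6-hydroxy-3,8-dimethyl-1,2,3,3a,4,5,6,7-octahydroazulene-5-carboxylate | CC1=C2CC[C@H](C)[C@@H]2C[C@H](C(=O)OCC)[C@@H](O)C1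
F0 | step 4 | none | none
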